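The target is a cis-(3R,4R)-isoflavan-4-ol, taken back to an isoflavone whose ring C is built in one pot around C2, C3 and C4. The feature exploited is that ring A is a phloroglucinol unit: its three oxygens (later O1, O5, O7) and three ring carbons are equivalent, so acylation by the ring B arylacetic acid forms C4–C4a without a regiochemical question, and a one-carbon electrophile from DMF then supplies C2, making C2–C3 and O1–C2 and closing ring C. The precursors are phloroglucinol and 5-bromo-4-hydroxy-2-methoxyphenylacetic acid, bromine marking C5' for later prenylation. C3 and C4 are set last by transfer hydrogenation with dynamic kinetic resolution.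

Key step: step 4

Remark: the 4'-OH next to bromine in 10 is expected to be almost as acidic as the 7-OH, so O-methylation is deferred until bromine has been exchanged for prenyl, when the 7-OH should be the only readily ionised phenol; ring B is carried unprotected throughout.

Step 1
Reactants: 1 4-hydroxy-2-methoxybenzaldehyde
Product: 2 5-bromo-4-hydroxy-2-methoxybenzaldehyde
Conditions: NBS (1.0 equiv), MeCN, 0 °C to rt
Reagents that add atoms: N-bromosuccinimide, O=C1CCC(=O)N1Br
Why: Electrophilic aromatic bromination should go to C5, which is ortho to the free hydroxyl and para to the methoxy group and is less crowded than C3 between the two oxygens, while the formyl group tempers the ring enough for monobromination.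

Step 2
Reactants: 2 5-bromo-4-hydroxy-2-methoxybenzaldehyde; 3 N-acetylglycine
Product: 4 (Z)-4-(4-acetoxy-5-bromo-2-methoxybenzylidene)-2-methyl-1,3-oxazol-5(4H)-one
Conditions: Ac2O, NaOAc, 100 °C; crude solid taken on
Reagents that add atoms: acetic anhydride, CC(=O)OC(C)=O
Why: Erlenmeyer–Plöchl azlactone synthesis, in which Ac2O cyclodehydrates N-acetylglycine to the 2-methyloxazolone, its C4 methylene condenses with the aldehyde in a Perkin-type reaction, and concurrent O-acetylation of the phenol keeps the aldehyde electrophilic; the Z alkene is the usual thermodynamic outcome and has no consequence later.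

Step 3
Reactants: 4 (Z)-4-(4-acetoxy-5-bromo-2-methoxybenzylidene)-2-methyl-1,3-oxazol-5(4H)-one
Product: 6 2-(5-bromo-4-hydroxy-2-methoxyphenyl)acetic acid, via arylpyruvic acid 5 (not isolated)
Conditions: NaOH (10% aq), reflux, N2; then H2O2 (30%), 5 °C to rt; HCl to pH 2
Reagents that add atoms: water, O; hydrogen peroxide, OO
Why: Alkaline hydrolysis opens the azlactone and cleaves the enamide and the aryl acetate to give arylpyruvate 5, and hydroperoxide then adds to the keto group and fragments with loss of CO2 (oxidative decarboxylation of an α-keto acid, the classical azlactone route to arylacetic acids), the aryl bromide and methyl ether being inert to aqueous base.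

Step 4
Reactants: 7 phloroglucinol (anhydrous); 6 2-(5-bromo-4-hydroxy-2-methoxyphenyl)acetic acid; 8 N,N-dimethylformamide
Product: 10 3-(5-bromo-4-hydroxy-2-methoxyphenyl)-5,7-dihydroxy-4H-chromen-4-one, via deoxybenzoin 9 (not isolated)
Conditions: BF3·OEt2 (solvent), 85 °C; cool, then DMF, MeSO2Cl, 50 to 75 °C; aq NaOAc, 60 °C
Reagents that add atoms: none
Why: BF3 turns the acid into an acylating species and phloroglucinol is C-acylated (Friedel–Crafts) to form C4–C4a, giving deoxybenzoin 9, which stays in the flask as the O–BF2 chelate of its C4 carbonyl and an ortho hydroxyl. DMF and MeSO2Cl then generate a Vilsmeier-type iminium electrophile that attacks the chelated enol at the benzylic carbon (C2–C3), and loss of the leaving group gives a C3-bound iminium. A ring A hydroxyl ortho to the acyl group adds to the iminium carbon in a 6-exo-trig closure (O1–C2), and loss of Me2NH leaves the 4H-chromen-4-one, so ring C is the only ring formed. The closest known reaction is the one-pot conversion of a phenol and an arylacetic acid into an isoflavone in BF3·OEt2 with DMF and MeSO2Cl, used here on its usual substrate class. No stereocentre is created. The step needs monoacylation and attack of the one-carbon electrophile at the methylene carbon: the first acyl group and its boron chelate deactivate ring A, the chelated enol is the most nucleophilic carbon, the threefold symmetry of phloroglucinol makes all ring positions and both flanking hydroxyls equivalent, and bromine, standing in for an acid-labile prenyl group, blocks C5' of ring B.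

Step 5
Reactants: 10 3-(5-bromo-4-hydroxy-2-methoxyphenyl)-5,7-dihydroxy-4H-chromen-4-one; 11 prenylboronic acid pinacol ester
Product: 12 5,7-dihydroxy-3-[4-hydroxy-2-methoxy-5-(3-methylbut-2-en-1-yl)phenyl]-4H-chromen-4-one
Conditions: 11 (2 equiv), Pd(OAc)2 (5 mol %), t-BuXPhos (10 mol %), K3PO4 (5 equiv, aq), THF, 65 °C, degassed; work-up at pH 6
Reagents that add atoms: none
Why: Suzuki–Miyaura coupling of an aryl bromide with an allylic boronate, in which the bulky di-tert-butylbiarylphosphine should favour the primary σ-allyl palladium species after transmetallation so that reductive elimination gives the linear prenyl product, while the phosphate base ionises the phenols and so shields the chromone from ring opening.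

Step 6
Reactants: 12 5,7-dihydroxy-3-[4-hydroxy-2-methoxy-5-(3-methylbut-2-en-1-yl)phenyl]-4H-chromen-4-one
Product: 13 5-hydroxy-3-[4-hydroxy-2-methoxy-5-(3-methylbut-2-en-1-yl)phenyl]-7-methoxy-4H-chromen-4-one
Conditions: K2CO3 (1.0 equiv), MeI (1.1 equiv), DMF, 0 °C to rt
Reagents that add atoms: iodomethane, CI
Why: Williamson O-methylation under acidity control, since one equivalent of carbonate should ionise only the 7-OH (a vinylogous acid para to C4=O), whereas the 5-OH is held in a hydrogen bond to C4=O and the 4'-OH, now next to an alkyl group, should be about three pKa units weaker.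

Step 7
Reactants: 13 5-hydroxy-3-[4-hydroxy-2-methoxy-5-(3-methylbut-2-en-1-yl)phenyl]-7-methoxy-4H-chromen-4-one
Product: 15 (3R,4R)-3-[4-hydroxy-2-methoxy-5-(3-methylbut-2-en-1-yl)phenyl]-7-methoxy-3,4-dihydro-2H-chromene-4,5-diol, via isoflavanone 14 (not isolated)
Conditions: RuCl(p-cymene)[(R,R)-TsDPEN] (5 mol %), HCO2H/Et3N (1:2), EtOAc, 40 °C; aq NaHCO3 work-up, Et3N-washed silica
Reagents that add atoms: none
Why: Noyori–Ikariya asymmetric transfer hydrogenation, in which conjugate reduction of C2=C3 gives isoflavanone 14, whose C3 epimerises through the enol in the amine-rich medium, and the (R,R)-catalyst, which gives (R)-alcohols from 4-chromanone-type aryl ketones, delivers hydride to C4 anti to the C3 aryl group of the matched (3R)-ketone, so that dynamic kinetic resolution should give the cis-(3R,4R) alcohol while the isolated prenyl alkene and the phenols stay untouched and the acid-labile benzylic alcohol never meets free acid.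

Compound list
1 | 4-hydroxy-2-methoxybenzaldehyde | COc1cc(O)ccc1C=O | starting material
2 | 5-bromo-4-hydroxy-2-methoxybenzaldehyde | COc1cc(O)c(Br)cc1C=O | intermediate
3 | N-acetylglycine | CC(=O)NCC(=O)O | starting material
4 | (Z)-4-(4-acetoxy-5-bromo-2-methoxybenzylidene)-2-methyl-1,3-oxazol-5(4H)-one | CC(=O)Oc1cc(OC)c(/C=C2\N=C(C)OC2=O)cc1Br | intermediate
5 | 3-(5-bromo-4-hydroxy-2-methoxyphenyl)-2-oxopropanoic acid (arylpyruvic acid, present as its sodium salt, not isolated) | COc1cc(O)c(Br)cc1CC(=O)C(=O)O | intermediate
6 | 2-(5-bromo-4-hydroxy-2-methoxyphenyl)acetic acid | COc1cc(O)c(Br)cc1CC(=O)O | intermediate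
7 | phloroglucinol (benzene-1,3,5-triol) | Oc1cc(O)cc(O)c1 | starting material
8 | N,N-dimethylformamide | CN(C)C=O | starting material
9 | 2-(5-bromo-4-hydroxy-2-methoxyphenyl)-1-(2,4,6-trihydroxyphenyl)ethan-1-one (deoxybenzoin, held as its BF2 chelate, not isolated) | COc1cc(O)c(Br)cc1CC(=O)c1c(O)cc(O)cc1O | intermediate
10 | 3-(5-bromo-4-hydroxy-2-methoxyphenyl)-5,7-dihydroxy-4H-chromen-4-one | Oc1cc(O)c2c(c1)occ(-c1cc(Br)c(O)cc1OC)c2=O | intermediate
11 | prenylboronic acid pinacol ester (4,4,5,5-tetramethyl-2-(3-methylbut-2-en-1-yl)-1,3,2-dioxaborolane) | CC(C)=CCB1OC(C)(C)C(C)(C)O1 | starting material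
12 | 5,7-dihydroxy-3-[4-hydroxy-2-methoxy-5-(3-methylbut-2-en-1-yl)phenyl]-4H-chromen-4-one | Oc1cc(O)c2c(c1)occ(-c1cc(CC=C(C)C)c(O)cc1OC)c2=O | intermediate
13 | 5-hydroxy-3-[4-hydroxy-2-methoxy-5-(3-methylbut-2-en-1-yl)phenyl]-7-methoxy-4H-chromen-4-one | COc1cc(O)c2c(c1)occ(-c1cc(CC=C(C)C)c(O)cc1OC)c2=O | intermediate
14 | 5-hydroxy-3-[4-hydroxy-2-methoxy-5-(3-methylbut-2-en-1-yl)phenyl]-7-methoxy-2,3-dihydro-4H-chromen-4-one (isoflavanone, C3 configurationally labile, not isolated) | COc1cc(O)c2c(c1)OCC(c1cc(CC=C(C)C)c(O)cc1OC)C2=O | intermediate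
15 | (3R,4R)-3-[4-hydroxy-2-methoxy-5-(3-methylbut-2-en-1-yl)phenyl]-7-methoxy-3,4-dihydro-2H-chromene-4,5-diol (cis) | COc1cc(O)c2c(c1)OC[C@@H](c1cc(CC=C(C)C)c(O)cc1OC)[C@H]2O | target

Total step count: 7. Longest linear sequence: 7 steps (1 → 2 → 4 → 6 → 10 → 12 → 13 → 15).

Steps most likely to fail

Step 5. Coupling may leak through the tertiary allyl terminus and give the 1,1-dimethylallyl regioisomer, and the allylboronate may protodeboronate before it couples. The fallback sets out from 10. Suzuki–Miyaura coupling with allylboronic acid pinacol ester (PdCl2(dppf), K3PO4 aq, THF, 65 °C), where no regiochemical choice exists, should give 3-(5-allyl-4-hydroxy-2-methoxyphenyl)-5,7-dihydroxy-4H-chromen-4-one F1. Olefin cross-metathesis of F1 with excess 2-methyl-2-butene (second-generation Grubbs catalyst, CH2Cl2, 40 °C) should then turn allyl into prenyl and return to the route at 12.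

Step 7. Hydride transfer to C4=O may be slow because the carbonyl is hydrogen-bonded to the 5-OH and carries three oxygen donors, so the reaction may stall at the isoflavanone stage, and the electron-rich benzylic alcohol may ionise and dehydrate. The fallback sets out from 13. Silylation of both phenols (TBSOTf, 2,6-lutidine, CH2Cl2, 0 °C) should give 5-[(tert-butyldimethylsilyl)oxy]-3-{4-[(tert-butyldimethylsilyl)oxy]-2-methoxy-5-(3-methylbut-2-en-1-yl)phenyl}-7-methoxy-4H-chromen-4-one F2, whose ketone is no longer chelated. The same transfer hydrogenation with dynamic kinetic resolution should then give (3R,4R)-5-[(tert-butyldimethylsilyl)oxy]-3-{4-[(tert-butyldimethylsilyl)oxy]-2-methoxy-5-(3-methylbut-2-en-1-yl)phenyl}-7-methoxy-3,4-dihydro-2H-chromen-4-ol F3. Buffered desilylation (TBAF, AcOH, THF, 0 °C) returns to the route at 15.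

Step 4. In hot BF3·OEt2 the bromine may be transferred from C5' to phloroglucinol after ipso-protonation, and the iminium electrophile may attack ring A instead of the methylene carbon. The fallback sets out from 6 and moves the C4–C4a bond formation to low temperature. Amidation (CDI, THF, then aq NH3) should give 2-(5-bromo-4-hydroxy-2-methoxyphenyl)acetamide F4. Dehydration ((CF3CO)2O, pyridine, then aq NaHCO3) should give 2-(5-bromo-4-hydroxy-2-methoxyphenyl)acetonitrile F5. A Houben–Hoesch reaction of F5 with 7 (ZnCl2, HCl gas, Et2O, 0 °C) should give 2-(5-bromo-4-hydroxy-2-methoxyphenyl)-1-(2,4,6-trihydroxyphenyl)ethan-1-iminium chloride F6. Hydrolysis of F6 in hot water gives deoxybenzoin 9, which is then isolated and closed separately with 8, MeSO2Cl and BF3·OEt2 at 50–60 °C, returning to the route at 10.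

Further compounds
F1 | step 5 | 3-(5-allyl-4-hydroxy-2-methoxyphenyl)-5,7-dihydroxy-4H-chromen-4-one | Oc1cc(O)c2c(c1)occ(-c1cc(CC=C)c(O)cc1OC)c2=O
F2 | step 7 | 5-[(tert-butyldimethylsilyl)oxy]-3-{4-[(tert-butyldimethylsilyl)oxy]-2-methoxy-5-(3-methylbut-2-en-1-yl)phenyl}-7-methoxy-4H-chromen-4-one | COc1cc(O[Si](C)(C)C(C)(C)C)c2c(c1)occ(-c1cc(CC=C(C)C)c(O[Si](C)(C)C(C)(C)C)cc1OC)c2=O
F3 | step 7 | (3R,4R)-5-[(tert-butyldimethylsilyl)oxy]-3-{4-[(tert-butyldimethylsilyl)oxy]-2-methoxy-5-(3-methylbut-2-en-1-yl)phenyl}-7-methoxy-3,4-dihydro-2H-chromen-4-ol | COc1cc(O[Si](C)(C)C(C)(C)C)c2c(c1)OC[C@@H](c1cc(CC=C(C)C)c(O[Si](C)(C)C(C)(C)C)cc1OC)[C@H]2O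
F4 | step 4 | 2-(5-bromo-4-hydroxy-2-methoxyphenyl)acetamide | COc1cc(O)c(Br)cc1CC(N)=O
F5 | step 4 | 2-(5-bromo-4-hydroxy-2-methoxyphenyl)acetonitrile | COc1cc(O)c(Br)cc1CC#N
F6 | step 4 | 2-(5-bromo-4-hydroxy-2-methoxyphenyl)-1-(2,4,6-trihydroxyphenyl)ethan-1-iminium chloride | COc1cc(O)c(Br)cc1CC(=[NH2+])c1c(O)cc(O)cc1O.[Cl-]
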